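I have no constants for this flask, just two earlier runs of the same racemate and partner with less free catalyst, so I must read the outcome from how the left-handed and right-handed product grow.

the same everywhere: left-handed substrate 0.25 M; right-handed substrate 0.25 M; racemization catalyst 1.2 mM

|  | partner | free catalyst | remark | time |
|---|---|---|---|---|
| ochre | 0.50 M | 0.12 mM | run made earlier |  |
| grey | 0.50 M | 0.19 mM | run made earlier |  |
| flask | 0.500 M | 0.25 mM |  | 40 min |

| run | time / min | left-handed product / % | right-handed product / % |
|---|---|---|---|
| ochre | 2.50 | 17 | 14 |
| ochre | 4.00 | 20 | 15 |
| ochre | 8.00 | 25 | 16 |
| ochre | 12.0 | 27 | 19 |
| ochre | 20.0 | 28 | 20 |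
| ochre | 30.0 | 33 | 19 |
| grey | 5.00 | 30 | 22 |
| grey | 10.0 | 35 | 22 |
| grey | 15.0 | 36 | 21 |
| grey | 20.0 | 37 | 24 |
| grey | 25.0 | 34 | 23 |
| grey | 30.0 | 40 | 24 |

(standard deviation of a reading: 2 percentage points)

- left-handed product and right-handed product together, in percent of the left-handed substrate and right-handed substrate charged together, at 40 min
- excess of left-handed product over right-handed product in the product at 40 min
- whether the exchange between left-handed substrate and right-handed substrate keeps pace with the reaction: how far the product's excess at 40 min gets from its value without exchange to its value with instant exchange (above 80% keeps pace, below 20% hardly takes part, else lags behind)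

- free catalyst is single-handed; left-handed substrate and right-handed substrate are mirror images of each other, charged as a racemate, each of them at the stated concentration
- an excess is below zero if the other one leads

If the exchange between the substrates were instant, [left-handed substrate] would equal [right-handed substrate], and two steps differing by one ratio of constants would make the products in that ratio, the selectivity factor, so their excess would stay flat in time.

Does it stay flat? The first 3 readings of the grey run give 21.7% and the last 3 give 22.0%, so I read no fall.

Does it then move with free catalyst? The grey run, with 1.58 times the free catalyst of the ochre run, gives 21.8% against 18.6%, and with each reading scattering by 2 percentage points I do not tell the two apart.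

So I pool both runs and read 20.5%: this pooled excess, the summed left-handed product minus the summed right-handed product over their total, is a reading that hands the left-handed product 60.2% of the product, and I commit to it for the flask.

The forecast gives 70% (65% to 76%) of product and an excess of 23% (16% to 30%), reckoned “with exchange keeping pace”, hence keeps pace. My pooled excess is lower than its value, by 2.5 points, and I set no figure of my own on the total or the pace.

    partner + free catalyst + right-handed substrate → free catalyst + right-handed product (k = 44.0 /M²/s)
    left-handed substrate + racemization catalyst ⇌ right-handed substrate + racemization catalyst, rate k2*[racemization catalyst]*[left-handed substrate] forward; the back reaction follows from the equilibrium constant (k = 4.20 /M/s)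
    partner + free catalyst + left-handed substrate → free catalyst + left-handed product (k = 78.0 /M²/s)
    free catalyst ⇌ dormant form (K = 13.0, k = 6.80 × 10⁻⁴ /s)
    2 partner → self-condensation product (k = 0.00350 /M/s)
    partner → decomposed reagent (k = 6.20 × 10⁻⁴ /s)

The flask gives 66.7% of product at an excess of 23.3%, and its exchange lags behind, having come 63% of the way to the value with instant exchange from the 15.6% that a run without exchange gives at 40.0 min. Applied to that total, the pooled excess gives 40.2% of left-handed product, and the flask holds 41.1% at 40.0 min. In the neighbour flask charged with 0.20 M of partner, whose total is 32.8%, the pooled excess gives 19.8%, and that flask holds at 40.0 min a left-handed product of 20.6%.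

(The runs are calculated on assumed constants; noise was put on by code.)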